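## The problem

The target **15** is a cyclohex-2-ene with five substituted ring carbons: C1 carries OMe, C6 a free OH, C5 a benzoate, C4 a free OH, and the alkene carbon C3 a benzoyloxymethyl group (C7). There is no ring fusion to plan. The task is four contiguous stereocentres, (1S,4R,5R,6R), with C1/C6 trans, C6/C5 trans and C5/C4 cis, and five oxygens that end in four different states. The all-trans C1–C6–C5 triad is a threo,threo triol unit that exists ready-made as C2–C4 of D-xylose (**1**). C4 lies next to C5 and is the one centre that can reasonably be set under control of its neighbour. The C5 benzoate sits between a cis hydroxyl (C4) and a trans hydroxyl (C6), so base invites acyl migration, and hydride or alkoxide would remove it; both benzoates therefore have to arrive last, under neutral conditions. The allylic methyl ether and allylic alcohol flank C2=C3, which excludes strong Lewis acids and hydrogenolysis and so narrows the choice of hydroxyl protection. The enabling feature is the unit C2=C3(C7)–C4(OH): with C7 at the acyl level, C3 is the α-carbon of an acrylate and C4 the adjacent carbinol. This is the retron of a Morita–Baylis–Hillman reaction, so the ring can be closed at C3–C4 from an acyclic ω-formyl enethioate.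

## Retrosynthesis

**Benzoates last (15 ⇒ 13).** The acyl C–O bonds at O5 and O7 are cut, giving tetraol **13**. No benzoate would survive the hydride step or sit quietly beside a transient alkoxide, and distinguishing O5 from O6 by two different protecting groups from the sugar stage would cost at least two more steps. In **13** the ring hydroxyls are arranged like those of a β-galactoside (O4 axial-like, O5 and O6 equatorial, C7–OH in place of the primary hydroxyl). Tin-acetal acylation is known to select the primary oxygen and the equatorial oxygen of the cis pair in that arrangement. The forward step must deliver exactly two acylations without migration.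

**Unmasking (13 ⇒ 12 ⇒ 11).** The two O–CH2Ar bonds at O5 and O6 are cut, then C7 is returned from CH2OH to the thioester of **11**. Naphthalen-2-ylmethyl ethers are chosen because they tolerate both strong base and the hot aqueous acid needed earlier, and leave oxidatively without hydrogen; 4-methoxybenzyl would not survive the acid and benzyl could not be removed beside the alkene. Reduction precedes deprotection so that the very polar **13** appears only one step before the end.

**Key disconnection (11 ⇒ 10).** The C3–C4 bond is cut. Cutting C2=C3 instead (metathesis) would require the C4 carbinol to be set in a separate open-chain addition, and any cut inside C4–C5–C6–C1 would destroy the sugar-derived triad. Precursor **10** is acyclic and carries only the three stereocentres supplied by the sugar. The forward reaction must close one ring, form one C–C bond and set C4 cis to O5.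

**Chain assembly (10 ⇒ 9 ⇒ 7 + 8).** The C2=C3 bond is cut (Wittig, ylide **8** supplying C3 and C7) and C4 is returned to the alcohol level. Using the pyranose lactol **7** is what keeps this short: its ring oxygen is the oxygen on future C4. Olefination therefore liberates exactly that oxygen as the only free hydroxyl, a primary alcohol ready for oxidation. A furanose lactol would instead free the secondary oxygen on future C5 and require a protection/deprotection pair.

**Ethers and glycoside (7 ⇒ 6 ⇒ 5).** The anomeric C–O bond and the two naphthylmethyl ether bonds are cut. A methyl glycoside guards the anomeric carbon during the double etherification of the 3,4-diol of **5**. The forward hydrolysis must spare the ethers.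

**Differentiating sugar O2 (5 ⇒ 4 ⇒ 3 ⇒ 1).** The O–CH3 bond at sugar O2 (future O1) is cut. Only in the furanoside are O3 and O5 cis across a six-membered acetal, so that O2 is the single free hydroxyl of **3**. After methylation to **4**, acid equilibration to the pyranoside **5** moves the ring oxygen from O4 to O5 and exposes O3 and O4 together. Mapping: sugar C1→C2, C2→C1, C3→C6, C4→C5, C5→C4.

## Roads not taken

**Alternative 1:** The cut is at C1–O and C6–O, with the carbocycle taken ready-made. A chiral (salen)MnCl complex (trivalent manganese) with NaOCl monoepoxidises one enantiotopic alkene of the meso diene acetonide A1, giving vinyl epoxide A2 anti to the acetonide. Acid-catalysed methanolysis at the allylic carbon would then give A3, with C1–OMe/C6–OH trans and the C4/C5 cis-diol masked.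
- Merits: one catalytic enantioselective step and one SN2 opening fix all four stereocentres. The ring-bound oxygen pattern is reached in far fewer steps than the eight the chosen plan spends before **11**.
- Weak points: A2 and A3 carry hydrogen where C7 belongs, and C3 is an unactivated vinylic CH. Installing one carbon there needs a detour through a C3-halo or C4-carbonyl derivative, which costs redox steps or the C4 centre. Absolute configuration rests on the selectivity of a desymmetrisation that must also stop at one alkene, and A1 is not a shelf chemical.
- Comparison: this road is better for ring construction and catalytic economy. The chosen plan sets against it that C7 enters at the right oxidation level in the ring-closing step and that absolute configuration comes from the sugar.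

**Alternative 2:** The cut is at C4–O and C5–O of an arene. Whole cells of a recombinant Escherichia coli expressing toluene dioxygenase convert bromobenzene A4 into the cis-dihydrodiol A5; no ring closes.
- Merits: A5 has the correct absolute configuration at C4 and C5 in one step, and its bromine sits on C3, the carbon that needs C7. Acetonide formation, epoxidation of the distal alkene anti to the acetonide and methanolysis at C1 would then set C1 and C6. This is probably the shortest of the four roads, and in step count it is better than the chosen plan.
- Weak points: it needs fermentation capability or a costly purchase of A5. A5 is prone to dehydrative aromatisation and dimerisation. The one-carbon homologation must be run on a hindered, oxygen-flanked vinyl bromide. The end-game differentiation of O4, O5 and O6 is no easier than here.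
- Comparison: the chosen plan is longer (eleven steps) but uses only bench reagents and a cheap sugar, and it distinguishes O1 (methyl) from O6 at the outset instead of through a regioselective epoxide opening.

**Alternative 3:** The cuts are C3–C4 and C5–C6. Furfuryl acetate A6 and vinylene carbonate A7 combine in an endo Diels–Alder reaction to the 7-oxanorbornene A8. An SN2′ methanolysis of the oxygen bridge at C1, for example with [Rh(cod)Cl]2 (monovalent rhodium) and a chiral bisphosphine, would then give C1–OMe/C6–OH trans with C2=C3 in place.
- Merits: one step assembles all seven carbons and the oxygens at C4, C5, C6 and C7 from two commodity chemicals, with C7 already attached. It is the most convergent road.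
- Weak points: furan cycloadditions of this kind are reversible, need forcing conditions and give endo/exo mixtures. A8 is racemic, so half the material is lost to resolution unless an enantioselective opening works on a bridgehead-substituted, non-benzo-fused substrate. The nucleophile must attack the alkene carbon remote from the quaternary bridgehead. Carbonate, acetate and benzoate esters must be sorted at the end.
- Comparison: shorter and more convergent on paper. The chosen plan trades length for secure absolute and relative configuration at C1, C5 and C6.

Key step: step 8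

Remark on the chemistry: glycosides **2**–**6** and lactol **7** are carried as α/β mixtures at the anomeric carbon, which is not a stereocentre of the target and becomes sp2 carbon C2 in step 6 (their SMILES leave it open); ylide **8** is taken as a purchasable reagent.

Step 1
Reactants: 1 D-xylose
Product: 3 methyl 3,5-O-isopropylidene-α/β-D-xylofuranoside, via methyl α/β-D-xylofuranoside 2 (not isolated)
Conditions: HCl (0.5% in MeOH), rt; evaporate; then Me2C(OMe)2, CSA (cat.), acetone, rt
Reagents that add atoms: methanol, CO; 2,2-dimethoxypropane, COC(C)(C)OC
Why: Fischer glycosidation under kinetic control gives mainly the furanosides 2; acetal exchange then locks the cis-disposed O3 and O5 in a six-membered isopropylidene acetal (the same ring as in the familiar diacetonide of xylose), leaving O2 as the only free hydroxyl; pyranoside by-products cannot form this acetal and are removed by chromatography.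

Step 2
Reactants: 3 methyl 3,5-O-isopropylidene-α/β-D-xylofuranoside
Product: 4 methyl 3,5-O-isopropylidene-2-O-methyl-α/β-D-xylofuranoside
Conditions: NaH, MeI, THF–DMF, 0 °C → rt
Reagents that add atoms: iodomethane, CI
Why: Williamson etherification of the single free hydroxyl; acetal and glycoside are inert to NaH.

Step 3
Reactants: 4 methyl 3,5-O-isopropylidene-2-O-methyl-α/β-D-xylofuranoside
Product: 5 methyl 2-O-methyl-α/β-D-xylopyranoside
Conditions: HCl (2% in MeOH), reflux
Reagents that add atoms: methanol, CO
Why: Acid-catalysed transacetalisation removes the isopropylidene group and Fischer equilibration under thermodynamic control converts the furanosides into the more stable pyranosides (the anomeric methoxy group exchanges with the solvent), so the ring oxygen moves from O4 to O5 and the 3,4-diol is exposed; the small furanoside remainder is separated.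

Step 4
Reactants: 5 methyl 2-O-methyl-α/β-D-xylopyranoside
Product: 6 methyl 2-O-methyl-3,4-bis-O-(naphthalen-2-ylmethyl)-α/β-D-xylopyranoside
Conditions: NaH, 2-(bromomethyl)naphthalene, Bu4NI (cat.), DMF, 0 °C → rt
Reagents that add atoms: 2-(bromomethyl)naphthalene, BrCc1ccc2ccccc2c1
Why: Double Williamson etherification of the trans-diequatorial 3,4-diol; naphthylmethyl ethers are chosen because they tolerate the acid of step 5 and are later removed oxidatively without touching the alkene.

Step 5
Reactants: 6 methyl 2-O-methyl-3,4-bis-O-(naphthalen-2-ylmethyl)-α/β-D-xylopyranoside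
Product: 7 2-O-methyl-3,4-bis-O-(naphthalen-2-ylmethyl)-D-xylopyranose
Conditions: AcOH–1 M aq. H2SO4 (4:1), 85 °C
Reagents that add atoms: water, O
Why: Specific-acid-catalysed hydrolysis of the methyl pyranoside via the oxocarbenium ion; pentopyranosides hydrolyse readily, and arylmethyl ethers of the benzyl type, unlike 4-methoxybenzyl ethers, are expected to withstand these conditions.

Step 6
Reactants: 7 2-O-methyl-3,4-bis-O-(naphthalen-2-ylmethyl)-D-xylopyranose; 8 S-ethyl 2-(triphenyl-λ5-phosphanylidene)ethanethioate
Product: 9 S-ethyl (2E,4S,5R,6R)-7-hydroxy-4-methoxy-5,6-bis(naphthalen-2-ylmethoxy)hept-2-enethioate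
Conditions: PhMe, 80 °C
Reagents that add atoms: none
Why: Wittig olefination of the open-chain hydroxy-aldehyde tautomer of the lactol with a stabilised ylide gives the (E)-enethioate (new C2=C3 bond) and frees sugar O5 as the only hydroxyl; without base the 6-exo oxa-Michael return of that hydroxyl should stay slow.

Step 7
Reactants: 9 S-ethyl (2E,4S,5R,6R)-7-hydroxy-4-methoxy-5,6-bis(naphthalen-2-ylmethoxy)hept-2-enethioate
Product: 10 S-ethyl (2E,4S,5R,6S)-4-methoxy-5,6-bis(naphthalen-2-ylmethoxy)-7-oxohept-2-enethioate
Conditions: Dess–Martin periodinane, CH2Cl2, 0 °C → rt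
Reagents that add atoms: none
Why: Dess–Martin oxidation of the primary alcohol under near-neutral, non-enolising conditions, so the α-alkoxy stereocentre (future C5) is not epimerised; the aldehyde is used at once.

Step 8
Reactants: 10 S-ethyl (2E,4S,5R,6S)-4-methoxy-5,6-bis(naphthalen-2-ylmethoxy)-7-oxohept-2-enethioate
Product: 11 S-ethyl (3S,4R,5R,6R)-6-hydroxy-3-methoxy-4,5-bis(naphthalen-2-ylmethoxy)cyclohex-1-ene-1-carbothioate
Conditions: PMe3 (0.3 equiv), CH2Cl2 (0.02 M), rt
Reagents that add atoms: none
Why: Intramolecular Morita–Baylis–Hillman reaction of an ω-formyl α,β-unsaturated thioester, a known cyclisation type for six-membered rings that tolerates enolisable aldehydes. PMe3 adds reversibly to C2 (target numbering), the phosphonium thioester enolate attacks the C4 aldehyde through C3, and proton transfer followed by E1cB loss of the phosphine restores C2=C3 and turns the phosphine over. The thioester is preferred to an ester because it is the better Michael acceptor and gives the more acidic α-proton, which speeds addition and the turnover-limiting elimination. The ring closes in a 6-(enolexo)-exo-trig mode: the enolate C3=C7 bond lies outside the forming ring and the carbonyl oxygen of C4 ends exocyclic. In the chair-like transition state the OMe at C1 and the naphthylmethoxy groups at C6 and C5 are all equatorial, which places the forming C3–C4 bond anti to the C5–O bond (polar Felkin–Anh arrangement). The new stereocentre C4 is therefore controlled by C5: the carbonyl oxygen should sit gauche to C6, that is axial, giving the (4R) alcohol cis to O5; this isomer also avoids allylic 1,2-strain with the C3 thioester, so reversibility of the aldol step works in the same direction. The step needs this facial selectivity and needs cyclisation to outrun dimerisation and β-elimination at the α-alkoxy aldehyde; high dilution, the weakly basic phosphine and the absence of added base should secure the latter two.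

Step 9
Reactants: 11 S-ethyl (3S,4R,5R,6R)-6-hydroxy-3-methoxy-4,5-bis(naphthalen-2-ylmethoxy)cyclohex-1-ene-1-carbothioate
Product: 12 (1R,4S,5R,6R)-2-(hydroxymethyl)-4-methoxy-5,6-bis(naphthalen-2-ylmethoxy)cyclohex-2-en-1-ol
Conditions: iBu2AlH (4 equiv), CH2Cl2, −78 → 0 °C; aq. KNaC4H4O6 (potassium sodium tartrate)
Reagents that add atoms: none
Why: Hydride reduction of the thioester through the enal to the allylic alcohol (1,2-selective with iBu2AlH); the free C4 hydroxyl only consumes one hydride and the ethers are inert.

Step 10
Reactants: 12 (1R,4S,5R,6R)-2-(hydroxymethyl)-4-methoxy-5,6-bis(naphthalen-2-ylmethoxy)cyclohex-2-en-1-ol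
Product: 13 (1S,2R,3R,6S)-4-(hydroxymethyl)-6-methoxycyclohex-4-ene-1,2,3-triol
Conditions: DDQ (3 equiv), CH2Cl2–H2O (10:1), 0 °C → rt
Reagents that add atoms: none
Why: Oxidative cleavage of the electron-rich naphthylmethyl ethers by DDQ (hydride abstraction, then hydrolysis of the oxocarbenium ions by water); the allylic alcohols, flanked by electron-withdrawing oxygens, should be oxidised much more slowly, and the aqueous medium disfavours acetal formation with the neighbouring hydroxyl.

Step 11
Reactants: 13 (1S,2R,3R,6S)-4-(hydroxymethyl)-6-methoxycyclohex-4-ene-1,2,3-triol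
Product: 15 [(3S,4R,5R,6R)-5-(benzoyloxy)-4,6-dihydroxy-3-methoxycyclohex-1-en-1-yl]methyl benzoate (target), via 4,5-O-dibutylstannylene acetal 14 (not isolated)
Conditions: Bu2SnO (1.2 equiv), MeOH, reflux; evaporate; then BzCl (2.1 equiv), PhMe, 0 °C → rt
Reagents that add atoms: benzoyl chloride, O=C(Cl)c1ccccc1
Why: Stannylene-acetal-mediated acylation: the cis-vicinal O4/O5 pair forms the five-membered tin acetal whose equatorial oxygen (O5) is the activated one, and the primary allylic O7 is the most accessible free hydroxyl; 13 mirrors methyl β-D-galactopyranoside, which the same reagents convert into its 3,6-dibenzoate, and the base-free conditions avoid migration of the C5 benzoate to O4 or O6.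

## Compound list

1 | D-xylose | O=C[C@H](O)[C@@H](O)[C@H](O)CO | starting material
2 | methyl α/β-D-xylofuranoside | COC1[C@H](O)[C@@H](O)[C@@H](CO)O1 | intermediate (not isolated)
3 | methyl 3,5-O-isopropylidene-α/β-D-xylofuranoside | COC1[C@H](O)[C@H]2OC(C)(C)OC[C@H]2O1 | intermediate
4 | methyl 3,5-O-isopropylidene-2-O-methyl-α/β-D-xylofuranoside | COC1[C@H](OC)[C@H]2OC(C)(C)OC[C@H]2O1 | intermediate
5 | methyl 2-O-methyl-α/β-D-xylopyranoside | COC1[C@H](OC)[C@@H](O)[C@H](O)CO1 | intermediate
6 | methyl 2-O-methyl-3,4-bis-O-(naphthalen-2-ylmethyl)-α/β-D-xylopyranoside | COC1[C@H](OC)[C@@H](OCc2ccc3ccccc3c2)[C@H](OCc2ccc3ccccc3c2)CO1 | intermediate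
7 | 2-O-methyl-3,4-bis-O-(naphthalen-2-ylmethyl)-D-xylopyranose | OC1[C@H](OC)[C@@H](OCc2ccc3ccccc3c2)[C@H](OCc2ccc3ccccc3c2)CO1 | intermediate
8 | S-ethyl 2-(triphenyl-λ5-phosphanylidene)ethanethioate | CCSC(=O)C=P(c1ccccc1)(c1ccccc1)c1ccccc1 | starting material
9 | S-ethyl (2E,4S,5R,6R)-7-hydroxy-4-methoxy-5,6-bis(naphthalen-2-ylmethoxy)hept-2-enethioate | CCSC(=O)/C=C/[C@H](OC)[C@@H](OCc1ccc2ccccc2c1)[C@H](OCc1ccc2ccccc2c1)CO | intermediate
10 | S-ethyl (2E,4S,5R,6S)-4-methoxy-5,6-bis(naphthalen-2-ylmethoxy)-7-oxohept-2-enethioate | CCSC(=O)/C=C/[C@H](OC)[C@@H](OCc1ccc2ccccc2c1)[C@H](OCc1ccc2ccccc2c1)C=O | intermediate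
11 | S-ethyl (3S,4R,5R,6R)-6-hydroxy-3-methoxy-4,5-bis(naphthalen-2-ylmethoxy)cyclohex-1-ene-1-carbothioate | CO[C@H]1C=C(C(=O)SCC)[C@@H](O)[C@@H](OCc2ccc3ccccc3c2)[C@@H]1OCc1ccc2ccccc2c1 | intermediate
12 | (1R,4S,5R,6R)-2-(hydroxymethyl)-4-methoxy-5,6-bis(naphthalen-2-ylmethoxy)cyclohex-2-en-1-ol | CO[C@H]1C=C(CO)[C@@H](O)[C@@H](OCc2ccc3ccccc3c2)[C@@H]1OCc1ccc2ccccc2c1 | intermediate
13 | (1S,2R,3R,6S)-4-(hydroxymethyl)-6-methoxycyclohex-4-ene-1,2,3-triol | CO[C@H]1C=C(CO)[C@@H](O)[C@@H](O)[C@@H]1O | intermediate
14 | 4,5-O-dibutylstannylene acetal of 13 (target numbering, drawn as the monomer) | CO[C@H]1C=C(CO)[C@H]2O[Sn](CCCC)(CCCC)O[C@H]2[C@@H]1O | intermediate (not isolated)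
15 | [(3S,4R,5R,6R)-5-(benzoyloxy)-4,6-dihydroxy-3-methoxycyclohex-1-en-1-yl]methyl benzoate | CO[C@H]1C=C(COC(=O)c2ccccc2)[C@@H](O)[C@@H](OC(=O)c2ccccc2)[C@@H]1O | target

## Step count and least certain steps

Total: 11 steps. Longest linear sequence: 11 steps (1 → 15); ylide 8 enters in step 6.

**Step 8 (key step).** Most likely failure: stalled turnover, because phosphine addition to a γ-alkoxy enethioate is slow and the phosphonium enolate can divert by proton shift toward C1, with oligomerisation taking over; uncertain facial selectivity at C4 is the second concern. Fallback: from 10, lithium benzeneselenolate (PhSeLi, THF, −78 °C) adds stoichiometrically to C2 and the lithium enolate closes onto the aldehyde, giving S-ethyl 6-hydroxy-3-methoxy-4,5-bis(naphthalen-2-ylmethoxy)-2-(phenylselanyl)cyclohexane-1-carbothioate F1. Oxidation with H2O2–pyridine gives the selenoxide F2, which undergoes syn-elimination at room temperature toward the acidic C3–H (elimination toward the oxygen-bearing C1 is disfavoured). This returns to the route at 11.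

**Step 11.** Most likely failure: loss of regioselectivity (acylation at O6 or O4, or a third benzoate), because the tin reagent can also bridge the trans O5/O6 pair or O4/O7. Fallback: from 12, the primary hydroxyl alone is benzoylated (BzCl, 2,4,6-collidine, CH2Cl2, −40 °C) to [(3S,4R,5R,6R)-6-hydroxy-3-methoxy-4,5-bis(naphthalen-2-ylmethoxy)cyclohex-1-en-1-yl]methyl benzoate F3. DDQ then gives [(3S,4S,5R,6R)-4,5,6-trihydroxy-3-methoxycyclohex-1-en-1-yl]methyl benzoate F4. A borinic-acid-catalysed benzoylation (2-aminoethyl diphenylborinate cat., BzCl, iPr2NEt, MeCN), which selects the equatorial oxygen of a cis-1,2-diol, places the second benzoate on O5 and returns to the route at 15.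

**Step 5.** Most likely failure: partial loss of the naphthylmethyl ethers by acid-promoted ionisation before the glycoside is fully hydrolysed. Fallback: from 6, PhSSiMe3 with ZnI2 and Bu4NI (ClCH2CH2Cl, 60 °C) exchanges the anomeric methoxy group for a phenylthio group, giving phenyl 2-O-methyl-3,4-bis-O-(naphthalen-2-ylmethyl)-1-thio-D-xylopyranoside F5. This is hydrolysed under near-neutral conditions with NBS in acetone–water and returns to the route at 7.

**Step 10.** Most likely failure: over-oxidation of the primary allylic alcohol to the enal by DDQ during the slower cleavage of the second ether. Fallback: from 11, where the only allylic alcohol is deactivated by the conjugated thioester, DDQ is applied first to give S-ethyl (3S,4S,5R,6R)-4,5,6-trihydroxy-3-methoxycyclohex-1-ene-1-carbothioate F6. Reduction with excess iBu2AlH then returns to the route at 13.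

**Step 6.** Most likely failure: oxa-Michael ring closure of the liberated primary hydroxyl onto the enethioate at the temperature needed to open the lactol. Fallback: from 7, Wittig methylenation (Ph3P=CH2 from Ph3PCH3Br and nBuLi, THF) gives (2R,3R,4S)-4-methoxy-2,3-bis(naphthalen-2-ylmethoxy)hex-5-en-1-ol F7, which has no Michael acceptor. Cross-metathesis with S-ethyl prop-2-enethioate, using the second-generation Hoveyda–Grubbs catalyst (H2IMes)Cl2Ru=CH(C6H4-2-OiPr) in CH2Cl2 at 40 °C, then returns to the route at 9.

## Further compounds

F1 | step 8 | S-ethyl 6-hydroxy-3-methoxy-4,5-bis(naphthalen-2-ylmethoxy)-2-(phenylselanyl)cyclohexane-1-carbothioate (oxygenated carbons as in 11; the two new centres as formed) | CO[C@H]1C([Se]c2ccccc2)C(C(=O)SCC)[C@@H](O)[C@@H](OCc2ccc3ccccc3c2)[C@@H]1OCc1ccc2ccccc2c1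
F2 | step 8 | selenoxide of F1 | CO[C@H]1C([Se](=O)c2ccccc2)C(C(=O)SCC)[C@@H](O)[C@@H](OCc2ccc3ccccc3c2)[C@@H]1OCc1ccc2ccccc2c1
F3 | step 11 | [(3S,4R,5R,6R)-6-hydroxy-3-methoxy-4,5-bis(naphthalen-2-ylmethoxy)cyclohex-1-en-1-yl]methyl benzoate | CO[C@H]1C=C(COC(=O)c2ccccc2)[C@@H](O)[C@@H](OCc2ccc3ccccc3c2)[C@@H]1OCc1ccc2ccccc2c1
F4 | step 11 | [(3S,4S,5R,6R)-4,5,6-trihydroxy-3-methoxycyclohex-1-en-1-yl]methyl benzoate | CO[C@H]1C=C(COC(=O)c2ccccc2)[C@@H](O)[C@@H](O)[C@@H]1O
F5 | step 5 | phenyl 2-O-methyl-3,4-bis-O-(naphthalen-2-ylmethyl)-1-thio-α/β-D-xylopyranoside | c1ccccc1SC1[C@H](OC)[C@@H](OCc2ccc3ccccc3c2)[C@H](OCc2ccc3ccccc3c2)CO1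
F6 | step 10 | S-ethyl (3S,4S,5R,6R)-4,5,6-trihydroxy-3-methoxycyclohex-1-ene-1-carbothioate | CO[C@H]1C=C(C(=O)SCC)[C@@H](O)[C@@H](O)[C@@H]1O
F7 | step 6 | (2R,3R,4S)-4-methoxy-2,3-bis(naphthalen-2-ylmethoxy)hex-5-en-1-ol | C=C[C@H](OC)[C@@H](OCc1ccc2ccccc2c1)[C@H](OCc1ccc2ccccc2c1)CO
A1 | alternative 1 | (3aR,7aS)-2,2-dimethyl-3a,7a-dihydro-1,3-benzodioxole (meso diene acetonide) | CC1(C)O[C@H]2C=CC=C[C@H]2O1
A2 | alternative 1 | monoepoxide of A1 anti to the acetonide (vinyl epoxide, enantiomer needed) | C1=C[C@H]2OC(C)(C)O[C@H]2[C@@H]3O[C@H]13
A3 | alternative 1 | methanolysis product of A2 (C1 methoxy, C6 hydroxyl, C4/C5 acetonide) | CO[C@H]1C=C[C@H]2OC(C)(C)O[C@H]2[C@@H]1O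
A4 | alternative 2 | bromobenzene | Brc1ccccc1
A5 | alternative 2 | (1S,2S)-3-bromocyclohexa-3,5-diene-1,2-diol | O[C@@H]1C(Br)=CC=C[C@@H]1O
A6 | alternative 3 | furfuryl acetate (furan-2-ylmethyl acetate) | CC(=O)OCc1ccco1
A7 | alternative 3 | vinylene carbonate (1,3-dioxol-2-one) | O=C1OC=CO1
A8 | alternative 3 | endo 7-oxanorbornene carbonate with bridgehead acetoxymethyl (enantiomer needed) | C1=C[C@@]2(COC(C)=O)[C@H]3OC(=O)O[C@H]3[C@@H]1O2
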